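The target is cut at the 1,3-dicarbonyl unit C6–C5–C16 (C6 enol ether, C16 ketone) shared by the cyclohexene ring C4–C5–C6–C18–C19–C20 and the pyranone; this unit is carried as an isoxazole. One intramolecular nitrile oxide–alkyne cycloaddition forms C5–C6 and O–C16 and so closes the carbocycle and the heterocycle together. Its precursor is a bicyclo[3.2.1]octan-8-one with an exo aldoxime on C18, the C30 thioester, the O25 lactone and, on C19, the cis-fused O21 lactone carrying the silyloxy alkyne. Two organocatalytic annulations build the core; an anti-selective allenylindium addition installs the alkyne; isoxazole opening, pyranone closure and a thioester–boronic acid coupling complete the target.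

Key step: step 23

Remarks on the chemistry:
- Atom labels (C2–C41, O21, O25) are those of the target SMILES.
- The cis fusion of the O21 lactone corresponds to an anti relationship between the C20 oxygen and the C3 side chain on C4 (chain C19–C20–C4–C5), so the propargylation must be anti-selective; a cyclic-transition-state allenylindium is used for that reason.
- Only one aldehyde (C20) is free at the propargylation; the C6 aldehyde stays masked as its dimethyl acetal until the oxime is made.
- In 5–8 and 12 the carbon between ketone and thioester (C30) is configurationally labile and is written without a descriptor.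

Step 1
Reactants: 1 diketene
Product: 3 S-ethyl 4-bromo-3-oxobutanethioate, via 4-bromo-3-oxobutanoyl bromide 2 (not isolated)
Conditions: Br2, CH2Cl2, −30 °C; then EtSH, −30 → 0 °C
Reagents that add atoms: bromine BrBr; ethanethiol CCS
Why: Brominative ring opening of diketene gives the 4-bromoacetoacetyl bromide, which ethanethiol acylates to the thioester (the standard entry to 4-haloacetoacetic acid derivatives); no stereocenter is formed.

Step 2
Reactants: 3 S-ethyl 4-bromo-3-oxobutanethioate; 4 (E)-4,4-dimethoxybut-2-enal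
Product: 6 S-ethyl 2-(dimethoxymethyl)-3-formyl-5-oxocyclopentane-1-carbothioate (2,3-trans), via acyclic Michael adduct 5 (not isolated)
Conditions: (R)-2-[diphenyl(trimethylsilyloxy)methyl]pyrrolidine (20 mol%), K2CO3, CHCl3, 4 °C → rt
Reagents that add atoms: none
Why: Organocatalytic domino Michael addition/intramolecular enamine α-alkylation: C30 of 3 attacks the iminium ion of 4 on the face left open by the (R)-catalyst (this sets C18, which is erased later), and the enamine then closes the cyclopentanone by SN2 at the bromomethyl ketone, which puts the formyl group on C19 trans to the acetal arm and thereby sets C19, the centre that is kept.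

Step 3
Reactants: 6 trans formyl cyclopentanone thioester
Product: 7 S-ethyl 2-(dimethoxymethyl)-3-(hydroxymethyl)-5-oxocyclopentane-1-carbothioate (2,3-trans)
Conditions: NaBH(OAc)3, AcOH, CH2Cl2, 0 °C → rt
Reagents that add atoms: none
Why: Chemoselective hydride reduction (triacetoxyborohydride reduces aldehydes but not ketones or the enolised β-keto thioester) removes the formyl group that would make C19–H too acidic in step 5; C19 is untouched.

Step 4
Reactants: 7 trans hydroxymethyl cyclopentanone thioester
Product: 8 S-ethyl 3-{[tert-butyl(diphenyl)silyl]oxymethyl}-2-(dimethoxymethyl)-5-oxocyclopentane-1-carbothioate (2,3-trans)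
Conditions: TBDPSCl, imidazole, DMF, 0 °C → rt
Reagents that add atoms: tert-butyl(chloro)diphenylsilane CC(C)(C)[Si](Cl)(c1ccccc1)c1ccccc1
Why: Silylation of the primary alcohol prevents its lactonisation onto the thioester and gives an ether that survives the acidic methanolysis of step 10.

Step 5
Reactants: 8 trans TBDPS ether
Product: 11 S-ethyl 3-{[tert-butyl(diphenyl)silyl]oxymethyl}-2-(dimethoxymethyl)-5-oxocyclopent-1-ene-1-carbothioate, via α-phenylselanyl thioester 9 (not isolated), via selenoxide 10 (not isolated)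
Conditions: PhSeCl, pyridine, CH2Cl2, 0 °C; then 30% H2O2, 0 °C → rt
Reagents that add atoms: none
Why: Selenoxide syn-elimination of the α-selenylated β-keto thioester can only run towards C18–H, so it erases the wrongly configured C18 and gives the C30=C18 enone under non-basic conditions that leave the C19 stereocenter intact.

Step 6
Reactants: 11 cyclopentenone thioester
Product: 12 S-ethyl 3-{[tert-butyl(diphenyl)silyl]oxymethyl}-2-(dimethoxymethyl)-5-oxocyclopentane-1-carbothioate (2,3-cis)
Conditions: Hantzsch ester (diethyl 2,6-dimethyl-1,4-dihydropyridine-3,5-dicarboxylate), SiO2, toluene, 60 °C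
Reagents that add atoms: none
Why: Conjugate transfer hydrogenation of the doubly activated alkene delivers hydride to C18 anti to the bulky silyloxymethyl group on C19 (substrate control), so the acetal arm ends cis to the C19 arm.

Step 7
Reactants: 13 3-[(tert-butyldimethylsilyl)oxy]propanal; 14 (triphenylphosphoranylidene)acetaldehyde
Product: 15 (E)-5-[(tert-butyldimethylsilyl)oxy]pent-2-enal
Conditions: toluene, 80 °C
Reagents that add atoms: none
Why: Wittig olefination with the stabilised formylmethylene ylide gives the (E)-enal selectively.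

Step 8
Reactants: 12 cis cyclopentanone thioester; 15 (E)-5-[(tert-butyldimethylsilyl)oxy]pent-2-enal
Product: 17 bicyclo[3.2.1]octan-8-one aldol (C23 carbinol, C29 silyloxyethyl side chain, exo arms on C18 and C19), via keto aldehyde Michael adduct 16 (not isolated)
Conditions: (R)-2-[diphenyl(trimethylsilyloxy)methyl]pyrrolidine (20 mol%), PhCO2H (20 mol%), toluene, 0 °C → rt; then DBU (0.2 equiv), rt
Reagents that add atoms: none
Why: Iminium-catalysed Michael addition followed by intramolecular aldol (α,α'-annulation of a cyclic β-keto ester with an enal): C30 adds on the ring face anti to both arms (substrate control, which makes them exo), the (R)-catalyst fixes C29 at the enal β-carbon, and the aldol of C22 onto the C23 aldehyde has to close cis to the first bond, the C23 carbinol configuration being irrelevant.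

Step 9
Reactants: 17 bicyclic aldol
Product: 18 bicyclo[3.2.1]oct-3-en-8-one (C23=C24 alkene)
Conditions: Burgess reagent (methyl N-(triethylammoniosulfonyl)carbamate), toluene, 70 °C
Reagents that add atoms: none
Why: Burgess syn-dehydration of the β-ketol can only give the C23=C24 alkene because C22 is a bridgehead; no stereocenter changes.

Step 10
Reactants: 18 bicyclic alkene
Product: 19 primary alcohol (C26–OH)
Conditions: PPTS, MeOH, rt
Reagents that add atoms: none
Why: Acid-catalysed methanolysis removes the primary TBS ether selectively in the presence of the TBDPS ether, and the dimethyl acetal is inert in methanol; the alcohol is oxidised at once to forestall attack on the thioester.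

Step 11
Reactants: 19 primary alcohol
Product: 20 carboxylic acid (C26 acid on the C28 side chain)
Conditions: (pyH)2Cr2O7 (PDC), DMF, rt
Reagents that add atoms: pyridinium dichromate c1cc[nH+]cc1.c1cc[nH+]cc1.[O-][Cr](=O)(=O)O[Cr](=O)(=O)[O-]
Why: Corey–Schmidt oxidation of a saturated primary alcohol to the acid in DMF works without aqueous acid and so spares acetal, thioester and alkene.

Step 12
Reactants: 20 γ,δ-unsaturated acid
Product: 21 iodolactone (O25 lactone cis-fused at C24–C29, iodine on C23)
Conditions: I2, NaHCO3, MeCN/H2O, 0 °C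
Reagents that add atoms: iodine II
Why: Iodolactonisation: the carboxylate on the C28 arm attacks C24 in a 5-exo mode anti to the iodonium ion, so O25 is delivered to the face that carries C28 (C24 set by C29, cis ring fusion) and iodine ends trans on C23.

Step 13
Reactants: 21 iodolactone
Product: 22 lactone thioester (C23 now CH2)
Conditions: Bu3SnH, AIBN, toluene, 80 °C
Reagents that add atoms: none
Why: Radical-chain tin hydride reduction removes the C23 iodide without touching ketone, lactone or thioester; no stereocenter is affected.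

Step 14
Reactants: 22 TBDPS-protected lactone thioester
Product: 23 C20 primary alcohol
Conditions: HF·pyridine, pyridine, THF, 0 °C → rt
Reagents that add atoms: none
Why: Fluoride-mediated desilylation buffered with pyridine frees the C20 hydroxyl while acetal, lactone and thioester are preserved.

Step 15
Reactants: 23 C20 primary alcohol
Product: 24 C20 aldehyde (exo formyl on C19)
Conditions: Dess–Martin periodinane, NaHCO3, CH2Cl2, rt
Reagents that add atoms: none
Why: Dess–Martin oxidation gives the aldehyde under buffered neutral conditions, which avoids epimerisation at C19.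

Step 16
Reactants: 25 (R)-1-phenylbut-3-yn-1-ol
Product: 26 (R)-tert-butyldimethyl[(1-phenylbut-3-yn-1-yl)oxy]silane
Conditions: TBSCl, imidazole, DMF, rt
Reagents that add atoms: tert-butyl(chloro)dimethylsilane CC(C)(C)[Si](C)(C)Cl
Why: Standard silylation protects the C8 hydroxyl until the pyranone closure; C8 is not involved.

Step 17
Reactants: 26 silyl ether of the alkynol
Product: 27 (R)-5-[(tert-butyldimethylsilyl)oxy]-N-methoxy-N-methyl-5-phenylpent-2-ynamide
Conditions: n-BuLi, THF, −78 °C; then ClC(=O)N(OMe)Me, −78 → 0 °C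
Reagents that add atoms: N-methoxy-N-methylcarbamoyl chloride CON(C)C(Cl)=O
Why: Acylation of the lithium acetylide gives the alkynyl Weinreb amide, whose carbonyl carbon becomes C4.

Step 18
Reactants: 27 alkynyl Weinreb amide
Product: 28 methyl (R)-7-[(tert-butyldimethylsilyl)oxy]-3-oxo-7-phenylhept-4-ynoate
Conditions: MeOAc, LiN(iPr)2 (2.2 equiv), THF, −78 °C; then 27, −78 → −40 °C
Reagents that add atoms: methyl acetate COC(C)=O
Why: Claisen-type acylation of the lithium enolate of methyl acetate by the Weinreb amide, whose chelated tetrahedral intermediate prevents over-addition, gives the alkynyl β-keto ester.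

Step 19
Reactants: 28 alkynyl β-keto ester
Product: 29 methyl (3S,7R)-7-[(tert-butyldimethylsilyl)oxy]-3-hydroxy-7-phenylhept-4-ynoate
Conditions: RuCl(p-cymene)[(S,S)-TsDPEN] (2 mol%), HCO2H/Et3N (5:2), rt
Reagents that add atoms: none
Why: Noyori asymmetric transfer hydrogenation of the alkynyl ketone, in which the alkyne acts as the π-substituent, should give the (S)-propargylic alcohol under control of the (S,S)-catalyst.

Step 20
Reactants: 29 (S)-propargylic alcohol
Product: 30 methyl (3S,7R)-7-[(tert-butyldimethylsilyl)oxy]-3-(methylsulfonyloxy)-7-phenylhept-4-ynoate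
Conditions: MsCl, Et3N, CH2Cl2, −78 °C; used without purification
Reagents that add atoms: methanesulfonyl chloride CS(Cl)(=O)=O
Why: Mesylation proceeds with retention at the carbinol carbon, and short cold exposure to base limits E1cB elimination of the β-mesyloxy ester.

Step 21
Reactants: 24 C20 aldehyde; 30 propargylic mesylate
Product: 33 acetal with the cis-fused O21 alkynyl lactone, via allenylindium reagent 31 (not isolated), via homopropargylic hydroxy ester 32 (not isolated)
Conditions: Pd(OAc)2 (5 mol%), PPh3 (5 mol%), InI, THF/HMPA (3:1), rt; then PPTS, CH2Cl2, rt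
Reagents that add atoms: none
Why: Marshall propargylation: zerovalent palladium displaces the mesylate in an anti SN2' sense, transmetalation to indium gives the chiral allenylindium 31, which adds to the aldehyde through a cyclic SE2' transition state to give the anti homopropargylic alcohol (C4 fixed by the axial chirality of 31 with net inversion of the mesylate centre, C20 by the anti preference of the cyclic transition state), and the γ-hydroxy ester then lactonises to the cis-fused O21 lactone.

Step 22
Reactants: 33 acetal lactone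
Product: 34 exo (E)-aldoxime on C18
Conditions: NH2OH·HCl, THF/H2O, rt → 40 °C
Reagents that add atoms: hydroxylamine hydrochloride NO.Cl
Why: The weakly acidic hydroxylammonium salt hydrolyses the dimethyl acetal and condenses with the freed C6 aldehyde in one operation, at a pH where free hydroxylamine is too scarce to attack the hindered thioester or the C41 ketone.

Step 23
Reactants: 34 exo aldoxime
Product: 36 isoxazole-fused pentacycle (C30 S-ethyl thioester, C8 silyl ether), via nitrile oxide 35 (not isolated)
Conditions: PhI(OAc)2, TFA (10 mol%), MeOH/CH2Cl2, 0 °C → rt, 5 mM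
Reagents that add atoms: none
Why: PhI(OAc)2 oxidises the aldoxime to the nitrile oxide 35, a 1,3-dipole that adds to the tethered alkyne in a concerted (3+2) process. The closest known reaction type is the intramolecular nitrile oxide–alkyne cycloaddition that gives ring-fused isoxazoles. The carbocycle C4–C5–C6–C18–C19–C20 closes in an exo mode (C6 bonds to the proximal alkyne carbon C5, six-membered ring), and the isoxazole C6–N–O–C16–C5 forms in the same event. No stereocenter is created. Regioselectivity is imposed by the tether C18–C19–C20–C4, which cannot deliver C6 to C16, and the cis O21 lactone together with the exo,cis arrangement at C18/C19 holds dipole and alkyne within bonding distance. Chemoselectivity for the alkyne is secured because no other dipolarophile is present (the cinnamoyl alkene is still a thioester), and high dilution suppresses dimerisation to the furoxan.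

Step 24
Reactants: 36 isoxazole
Product: 37 primary enaminone (C6–NH2, C16 ketone)
Conditions: Mo(CO)6, MeCN/H2O (15:1), 80 °C
Reagents that add atoms: none
Why: Mo(CO)6-mediated reductive cleavage of the isoxazole N–O bond in wet acetonitrile unmasks the vinylogous amide of the 1,3-diketone without affecting thioester, lactones or silyl ether.

Step 25
Reactants: 37 enaminone
Product: 39 dihydropyranone with the C30 S-ethyl thioester, via hydroxy enaminone 38 (not isolated)
Conditions: aq. HF, MeCN, 0 °C → rt; then TFA, CH2Cl2, rt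
Reagents that add atoms: none
Why: Desilylation followed by acid-catalysed conjugate addition of the C8 hydroxyl to C6 and loss of ammonia (vinylogous transamidation) closes the 2,3-dihydropyran-4-one; C8 keeps its configuration because only its O–H bond reacts.

Step 26
Reactants: 39 pyranone thioester; 40 (E)-styrylboronic acid
Product: 41 CNP0313292.4
Conditions: Pd2(dba)3 (5 mol%), tri(2-furyl)phosphine, Cu(thiophene-2-carboxylate) (1.5 equiv), THF, 50 °C
Reagents that add atoms: none
Why: Liebeskind–Srogl coupling: copper-assisted insertion of zerovalent palladium into the C–S bond and transmetalation from boron give the (E)-styryl ketone under neutral conditions with retention of the alkene geometry.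

Compound list
1 | diketene (4-methylideneoxetan-2-one) | C=C1CC(=O)O1 | starting material
2 | 4-bromo-3-oxobutanoyl bromide | O=C(Br)CC(=O)CBr | intermediate
3 | S-ethyl 4-bromo-3-oxobutanethioate | CCSC(=O)CC(=O)CBr | intermediate
4 | (E)-4,4-dimethoxybut-2-enal | COC(OC)/C=C/C=O | starting material
5 | S-ethyl 4-bromo-2-(1,1-dimethoxy-4-oxobutan-2-yl)-3-oxobutanethioate (C18 set by the catalyst) | CCSC(=O)C(C(=O)CBr)[C@H](CC=O)C(OC)OC | intermediate
6 | S-ethyl 2-(dimethoxymethyl)-3-formyl-5-oxocyclopentane-1-carbothioate; acetal (on C18) and formyl (on C19) trans; C19 as in the target, C18 inverted | COC(OC)[C@H]1[C@H](C=O)CC(=O)C1C(=O)SCC | intermediate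
7 | S-ethyl 2-(dimethoxymethyl)-3-(hydroxymethyl)-5-oxocyclopentane-1-carbothioate, 2,3-trans | COC(OC)[C@H]1[C@H](CO)CC(=O)C1C(=O)SCC | intermediate
8 | S-ethyl 3-{[tert-butyl(diphenyl)silyl]oxymethyl}-2-(dimethoxymethyl)-5-oxocyclopentane-1-carbothioate, 2,3-trans | COC(OC)[C@H]1[C@H](CO[Si](c2ccccc2)(c2ccccc2)C(C)(C)C)CC(=O)C1C(=O)SCC | intermediate
9 | 1-(phenylselanyl) derivative of 8 (selenium on C30, anti to the acetal arm) | COC(OC)[C@H]1[C@H](CO[Si](c2ccccc2)(c2ccccc2)C(C)(C)C)CC(=O)[C@@]1([Se]c2ccccc2)C(=O)SCC | intermediate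
10 | selenoxide of 9 | COC(OC)[C@H]1[C@H](CO[Si](c2ccccc2)(c2ccccc2)C(C)(C)C)CC(=O)[C@@]1([Se](=O)c2ccccc2)C(=O)SCC | intermediate
11 | S-ethyl 3-{[tert-butyl(diphenyl)silyl]oxymethyl}-2-(dimethoxymethyl)-5-oxocyclopent-1-ene-1-carbothioate (C30=C18 alkene, C19 retained) | COC(OC)C1=C(C(=O)SCC)C(=O)C[C@H]1CO[Si](c1ccccc1)(c1ccccc1)C(C)(C)C | intermediate
12 | S-ethyl 3-{[tert-butyl(diphenyl)silyl]oxymethyl}-2-(dimethoxymethyl)-5-oxocyclopentane-1-carbothioate, 2,3-cis (C18 and C19 as in the target) | COC(OC)[C@@H]1[C@H](CO[Si](c2ccccc2)(c2ccccc2)C(C)(C)C)CC(=O)C1C(=O)SCC | intermediate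
13 | 3-[(tert-butyldimethylsilyl)oxy]propanal | CC(C)(C)[Si](C)(C)OCCC=O | starting material
14 | (triphenylphosphoranylidene)acetaldehyde | O=CC=P(c1ccccc1)(c1ccccc1)c1ccccc1 | starting material
15 | (E)-5-[(tert-butyldimethylsilyl)oxy]pent-2-enal | CC(C)(C)[Si](C)(C)OCC/C=C/C=O | intermediate
16 | Michael adduct: 12 bearing on C30 the 5-silyloxy-1-oxopentan-3-yl group (C29), new bond anti to both arms | COC(OC)[C@@H]1[C@H](CO[Si](c2ccccc2)(c2ccccc2)C(C)(C)C)CC(=O)[C@@]1(C(=O)SCC)[C@H](CC=O)CCO[Si](C)(C)C(C)(C)C | intermediate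
17 | S-ethyl 7-exo-(dimethoxymethyl)-6-exo-{[tert-butyl(diphenyl)silyl]oxymethyl}-4-hydroxy-8-oxo-2-{2-[(tert-butyldimethylsilyl)oxy]ethyl}bicyclo[3.2.1]octane-1-carbothioate (ring C1 = C30, C2 = C29, C4 = C23, C6 = C19, C7 = C18, C8 = C41; C2 side chain syn to the C8 bridge; C4 carbinol as a mixture) | COC(OC)[C@@H]3[C@H](CO[Si](c2ccccc2)(c2ccccc2)C(C)(C)C)[C@H]1C(O)C[C@H](CCO[Si](C)(C)C(C)(C)C)[C@]3(C(=O)SCC)C1=O | intermediate
18 | C23=C24 alkene from 17 (bicyclo[3.2.1]oct-3-en-8-one) | COC(OC)[C@@H]3[C@H](CO[Si](c2ccccc2)(c2ccccc2)C(C)(C)C)[C@H]1C=C[C@H](CCO[Si](C)(C)C(C)(C)C)[C@]3(C(=O)SCC)C1=O | intermediate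
19 | primary alcohol from 18 (2-hydroxyethyl group on C29) | COC(OC)[C@@H]3[C@H](CO[Si](c2ccccc2)(c2ccccc2)C(C)(C)C)[C@H]1C=C[C@H](CCO)[C@]3(C(=O)SCC)C1=O | intermediate
20 | carboxylic acid from 19 (carboxymethyl group on C29) | COC(OC)[C@@H]3[C@H](CO[Si](c2ccccc2)(c2ccccc2)C(C)(C)C)[C@H]1C=C[C@H](CC(=O)O)[C@]3(C(=O)SCC)C1=O | intermediate
21 | iodolactone: O25 γ-lactone cis-fused at C24–C29, iodine on C23 trans to O25 | COC(OC)[C@@H]3[C@H](CO[Si](c2ccccc2)(c2ccccc2)C(C)(C)C)[C@H]1[C@@H](I)[C@@H]2OC(=O)C[C@@H]2[C@]3(C(=O)SCC)C1=O | intermediate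
22 | lactone thioester core: exo dimethoxymethyl on C18, exo TBDPS-oxymethyl on C19 | COC(OC)[C@@H]3[C@H](CO[Si](c2ccccc2)(c2ccccc2)C(C)(C)C)[C@H]1C[C@@H]2OC(=O)C[C@@H]2[C@]3(C(=O)SCC)C1=O | intermediate
23 | core with exo hydroxymethyl on C19 | COC(OC)[C@@H]3[C@H](CO)[C@H]1C[C@@H]2OC(=O)C[C@@H]2[C@]3(C(=O)SCC)C1=O | intermediate
24 | core with exo formyl on C19 (C20 aldehyde) and exo dimethoxymethyl on C18 | COC(OC)[C@@H]3[C@H](C=O)[C@H]1C[C@@H]2OC(=O)C[C@@H]2[C@]3(C(=O)SCC)C1=O | intermediate
25 | (R)-1-phenylbut-3-yn-1-ol | C#CC[C@@H](O)c1ccccc1 | starting material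
26 | (R)-tert-butyldimethyl[(1-phenylbut-3-yn-1-yl)oxy]silane | C#CC[C@@H](O[Si](C)(C)C(C)(C)C)c1ccccc1 | intermediate
27 | (R)-5-[(tert-butyldimethylsilyl)oxy]-N-methoxy-N-methyl-5-phenylpent-2-ynamide | CON(C)C(=O)C#CC[C@@H](O[Si](C)(C)C(C)(C)C)c1ccccc1 | intermediate
28 | methyl (R)-7-[(tert-butyldimethylsilyl)oxy]-3-oxo-7-phenylhept-4-ynoate | COC(=O)CC(=O)C#CC[C@@H](O[Si](C)(C)C(C)(C)C)c1ccccc1 | intermediate
29 | methyl (3S,7R)-7-[(tert-butyldimethylsilyl)oxy]-3-hydroxy-7-phenylhept-4-ynoate | COC(=O)C[C@H](O)C#CC[C@@H](O[Si](C)(C)C(C)(C)C)c1ccccc1 | intermediate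
30 | methyl (3S,7R)-7-[(tert-butyldimethylsilyl)oxy]-3-(methylsulfonyloxy)-7-phenylhept-4-ynoate | COC(=O)C[C@H](OS(C)(=O)=O)C#CC[C@@H](O[Si](C)(C)C(C)(C)C)c1ccccc1 | intermediate
31 | allenylindium iodide mesylate: indium on C16, allene C16=C5=C4, C4 bearing H and CH2CO2Me, axial chirality from anti SN2' | CS(=O)(=O)O[In](I)C(C[C@@H](O[Si](C)(C)C(C)(C)C)c1ccccc1)=[C@]=C([H])CC(=O)OC | intermediate
32 | anti homopropargylic hydroxy ester (C20–OH, C4 bearing CH2CO2Me and the alkyne) | COC(OC)[C@@H]3[C@H]([C@H](O)[C@H](CC(=O)OC)C#CC[C@@H](O[Si](C)(C)C(C)(C)C)c2ccccc2)[C@H]1C[C@@H]2OC(=O)C[C@@H]2[C@]3(C(=O)SCC)C1=O | intermediate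
33 | C18 dimethyl acetal with the cis-fused O21 alkynyl lactone on C19 | COC(OC)[C@@H]3[C@H]([C@@H]2OC(=O)C[C@@H]2C#CC[C@@H](O[Si](C)(C)C(C)(C)C)c2ccccc2)[C@H]1C[C@@H]2OC(=O)C[C@@H]2[C@]3(C(=O)SCC)C1=O | intermediate
34 | exo (E)-aldoxime with alkynyl O21 lactone, C30 S-ethyl thioester and C8 silyl ether | O/N=C/[C@@H]3[C@H]([C@@H]2OC(=O)C[C@@H]2C#CC[C@@H](O[Si](C)(C)C(C)(C)C)c2ccccc2)[C@H]1C[C@@H]2OC(=O)C[C@@H]2[C@]3(C(=O)SCC)C1=O | intermediate
35 | nitrile oxide from 34 | [O-][N+]#C[C@@H]3[C@H]([C@@H]2OC(=O)C[C@@H]2C#CC[C@@H](O[Si](C)(C)C(C)(C)C)c2ccccc2)[C@H]1C[C@@H]2OC(=O)C[C@@H]2[C@]3(C(=O)SCC)C1=O | intermediate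
36 | isoxazole-fused pentacycle (C30 S-ethyl thioester, C8 silyl ether) | O=C1C[C@@H]2c3c(noc3C[C@@H](O[Si](C)(C)C(C)(C)C)c3ccccc3)[C@@H]3[C@H]([C@@H]2O1)[C@H]1C[C@@H]2OC(=O)C[C@@H]2[C@]3(C(=O)SCC)C1=O | intermediate
37 | primary enaminone (C6–NH2, C5=C6, C16 ketone) | O=C1C[C@@H]2C(C(=O)C[C@@H](O[Si](C)(C)C(C)(C)C)c3ccccc3)=C(N)[C@@H]3[C@H]([C@@H]2O1)[C@H]1C[C@@H]2OC(=O)C[C@@H]2[C@]3(C(=O)SCC)C1=O | intermediate
38 | C8 hydroxy enaminone | O=C1C[C@@H]2C(C(=O)C[C@@H](O)c3ccccc3)=C(N)[C@@H]3[C@H]([C@@H]2O1)[C@H]1C[C@@H]2OC(=O)C[C@@H]2[C@]3(C(=O)SCC)C1=O | intermediate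
39 | dihydropyranone bearing the C30 S-ethyl thioester | O=C1C[C@@H]2C3=C(O[C@@H](c4ccccc4)CC3=O)[C@@H]3[C@H]([C@@H]2O1)[C@H]1C[C@@H]2OC(=O)C[C@@H]2[C@]3(C(=O)SCC)C1=O | intermediate
40 | (E)-styrylboronic acid | OB(O)/C=C/c1ccccc1 | starting material
41 | CNP0313292.4 | O=C1C[C@@H]2C3=C(O[C@@H](c4ccccc4)CC3=O)[C@@H]3[C@H]([C@@H]2O1)[C@H]1C[C@@H]2OC(=O)C[C@@H]2[C@]3(C(=O)/C=C/c2ccccc2)C1=O | target

Total step count: 26. Longest linear sequence: 20 steps (steps 1–6, 8–15 and 21–26, from diketene 1 to 41).

Steps most likely to fail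

Step 23. The nitrile oxide may dimerise to the furoxan or be trapped by methanol before it reaches the alkyne if the fused lactone does not hold the two ends close enough, and the iodine oxidant may attack the thioester sulfur. The fallback uses a nitrone as the dipole and forms the same two bonds; it sets out from 33 and comes back at 39. The acetal of 33 is hydrolysed (Amberlyst-15, wet acetone) to the C6 aldehyde F1. Condensation with N-benzylhydroxylamine gives the N-benzyl nitrone F2, which on heating in toluene undergoes the intramolecular nitrone–alkyne cycloaddition to the ring-fused 4-isoxazoline F3. DBU opens the N–O bond of F3 by deprotonation at C6 and gives the N-benzyl enaminone F4. Treatment of F4 with aqueous HF and then TFA, as in step 25, should close the pyranone with loss of benzylamine and give 39.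

Step 21. The β-mesyloxy ester may lose methanesulfonic acid before the allenylmetal forms, zerovalent palladium may insert into the C30 thioester, and facial selectivity may erode if the reagent and the C19 stereocenter are mismatched. The fallback uses an isolated allenylboron reagent, so no palladium meets the thioester; it sets out from 29 and comes back at 33. The alcohol 29 is converted (ClCO2Me, pyridine) into the propargylic methyl carbonate F5. Copper-catalysed anti SN2' borylation (CuCl, Xantphos, KOtBu, B2pin2) turns F5 into the allenyl pinacolboronate F6 with transfer of chirality. F6 adds to aldehyde 24 on gentle warming through the same cyclic transition state to give 32 after work-up, and PPTS closes 32 to 33.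

Step 26. Insertion of palladium into the hindered bridgehead thioester may be slow, and decarbonylation of the acylpalladium species or protodeboronation of 40 may then take over. The fallback activates the acyl group without palladium insertion into the C–S bond; it sets out from 39 and comes back at 41. Thiophilic hydrolysis (AgO3SCF3, 2,6-lutidine, aqueous THF) gives the bridgehead carboxylic acid F7, which cannot decarboxylate through a bridgehead enol. The Ghosez reagent (1-chloro-N,N,2-trimethylprop-1-en-1-amine) converts F7 into the acid chloride F8. Stille acylation of F8 with (E)-tributyl(2-phenylethenyl)stannane and Pd(PPh3)4 should give 41.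

Further compounds
F1 | step 23 | C6 aldehyde from 33 (exo formyl on C18) | O=C[C@@H]3[C@H]([C@@H]2OC(=O)C[C@@H]2C#CC[C@@H](O[Si](C)(C)C(C)(C)C)c2ccccc2)[C@H]1C[C@@H]2OC(=O)C[C@@H]2[C@]3(C(=O)SCC)C1=O
F2 | step 23 | (Z)-N-benzyl nitrone of F1 | [O-]/[N+](Cc4ccccc4)=C\[C@@H]3[C@H]([C@@H]2OC(=O)C[C@@H]2C#CC[C@@H](O[Si](C)(C)C(C)(C)C)c2ccccc2)[C@H]1C[C@@H]2OC(=O)C[C@@H]2[C@]3(C(=O)SCC)C1=O
F3 | step 23 | ring-fused N-benzyl 4-isoxazoline (C6 sp3, configuration at C6 not defined and not carried on) | O=C1C[C@@H]2C3=C(C[C@@H](O[Si](C)(C)C(C)(C)C)c4ccccc4)ON(Cc4ccccc4)C3[C@@H]3[C@H]([C@@H]2O1)[C@H]1C[C@@H]2OC(=O)C[C@@H]2[C@]3(C(=O)SCC)C1=O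
F4 | step 23 | N-benzyl enaminone (C6–NHBn, C16 ketone) | O=C1C[C@@H]2C(C(=O)C[C@@H](O[Si](C)(C)C(C)(C)C)c3ccccc3)=C(NCc3ccccc3)[C@@H]3[C@H]([C@@H]2O1)[C@H]1C[C@@H]2OC(=O)C[C@@H]2[C@]3(C(=O)SCC)C1=O
F5 | step 21 | methyl (3S,7R)-7-[(tert-butyldimethylsilyl)oxy]-3-(methoxycarbonyloxy)-7-phenylhept-4-ynoate | COC(=O)C[C@H](OC(=O)OC)C#CC[C@@H](O[Si](C)(C)C(C)(C)C)c1ccccc1
F6 | step 21 | allenyl pinacolboronate (boron on C16, same axial chirality as 31) | CC1(C)OB(OC1(C)C)C(C[C@@H](O[Si](C)(C)C(C)(C)C)c1ccccc1)=[C@]=C([H])CC(=O)OC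
F7 | step 26 | bridgehead carboxylic acid from 39 | O=C1C[C@@H]2C3=C(O[C@@H](c4ccccc4)CC3=O)[C@@H]3[C@H]([C@@H]2O1)[C@H]1C[C@@H]2OC(=O)C[C@@H]2[C@]3(C(=O)O)C1=O
F8 | step 26 | bridgehead acid chloride | O=C1C[C@@H]2C3=C(O[C@@H](c4ccccc4)CC3=O)[C@@H]3[C@H]([C@@H]2O1)[C@H]1C[C@@H]2OC(=O)C[C@@H]2[C@]3(C(=O)Cl)C1=O
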